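The vessel is a closed, stirred, isothermal flask charged with undissolved solid substrate, and I count target as a fraction of that charge.

| flask | solid substrate | remark | time |
|---|---|---|---|
| south | 0.34 mM | run made earlier |  |
| north-east | 3.3 mM | run made earlier |  |
| beta | 1.0 mM |  | 3.0 min |
| epsilon | 4.0 mM |  | 3.0 min |
| alpha | 0.60 mM |  | 3.0 min |
| delta | 0.50 mM |  | 3.0 min |

| south: time / s | south: target / % | north-east: time / s | north-east: target / % |
|---|---|---|---|
| 25.0 | 1.6 | 10.0 | 0.6 |
| 50.0 | 4.5 | 15.0 | 0 |
| 60.0 | 5.1 | 40.0 | 0 |
| 90.0 | 8.9 | 90.0 | 0.8 |

(readings scatter by 0.5 percentage points)

- at the start none of the solid substrate is in solution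
- what has only dissolved of solid substrate counts as not reacted
- a reading or a percentage of target counts all its forms, free or not

* ranking by amount of target, in percent of the solid substrate charged, from high to low, at 3.0 min (beta / epsilon / alpha / delta)
* the amount of target, in percent of the solid substrate charged of the flask you put first, at 3.0 min
* the amount of target, in percent of the solid substrate charged of the flask you put last, at 3.0 min

I replace each curve by its mean slope. The south reading of 8.9% at 90.0 s, rescaled to the north-east charge, becomes 0.917%. North-east reads 0.8% with a scatter of 0.5 percentage points, so these two readings agree on one amount of target per unit time, a pseudo-zero-order picture. One dimensionless number then serves. For delta it is 12.1%: this reach, the mean south rate times the time over the charge, is my estimate of the share of its own charge that a flask still holding solid substrate turns into target. For epsilon it is 1.51%, so I rank delta, the smallest of the asked charges, first. To test the mean, I note that the later south slope reads steeper than the mean slope, though both rest on readings with a scatter of 0.5 points. Continuing that slope gives delta 12.8%, so I expect the reach to run somewhat low.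

The forecast gives delta > alpha > beta > epsilon, with 12% and 1.5%, on the ground of “zero order in the charge, with excess solid holding the dissolved level constant”.

The flask gives delta > alpha > beta > epsilon, with 16.0% and 2.00%, so the forecast stands within its tolerance. Delta and epsilon hold equal amounts of target, and delta stands at 1.32 times its reach.

    starting material + 2 target → 3 target (k = 48000 M⁻² s⁻¹)
    starting material → target (k = 0.00130 s⁻¹)
    target → over-reaction product (k = 5.10 × 10⁻⁵ s⁻¹)
    crystals ⇌ target, rate k4*(cs4 - [target]) while solid is left; crystals form when [target] > cs4 (solubility = 0.870 mM, k = 1.80 s⁻¹)
    solid substrate ⇌ starting material, rate k5*(cs5 - [starting material]) while solid is left; crystals form when [starting material] > cs5 (solubility = 0.390 mM, k = 0.0360 s⁻¹)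

The neighbour of delta charged with 0.20 mM has a reach of 30.3%, yet it gives 20.2%, so the rule misses there by 10 points. At 3.0 min delta still holds 9.15% as solid substrate, while the neighbour holds 0%, with 79.7% standing as starting material.

The data come from a simulation from invented constants; scatter was added.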